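**Retrosynthetic overview**
1. The spiro 1,3-dioxan-4-one is opened last, at the ester bond and at the bond from the cage C2 oxygen to the spiro carbon. This gives cage β-hydroxy acid 22 and hydroxy-pyranoquinone 30.
2. In the cage, the bicyclo[2.2.2]octenone bond C5–C(=O) comes from acyl-anion (benzoin) closure of an aldehyde on Cα onto the C5 enone carbonyl. The lactone carbon comes from oxidation of the vinyl methyl C10, and the prenyl group from an allyl placeholder by cross-metathesis.
3. Feature: the cage CH (C1), its gem-dimethyl ether carbon (C7 with both methyls), the cage CH2 (C6), the carbinol carbon C5, the alkene C3=C4, the lactone carbon C10 and the O-bearing bridgehead C2 are the ten carbons of (+)-3-carene with the cyclopropane bond C6–C7 cut. The tetrahydrofuran ring (O–C7–C1–C2–Cα) is closed when the Cα hydroxyl opens that bond in a car-3-en-5-one.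
4. Precursor: the C2–Cα bond by Stille coupling on a C2 enol triflate made from car-3-ene-2,5-dione; the C2–O bond by epoxidation anti to the gem-dimethyl bridge followed by E1cB opening; Cα by chelation-controlled allylation of an α-keto ester.
5. Ring order: cyclopropane and six-membered ring from the chiral pool, then tetrahydrofuran (step 9), bicyclo[2.2.2]octenone (step 12), the pyran of the quinone (step 19, separate branch), spiro dioxanone (step 20).

Key step: step 9

Remark on numbering: carane numbering is used for all carene-derived compounds (C1, C6 = cyclopropane CH carbons; C7 = gem-dimethyl carbon; C3 carries the methyl C10). β is the ring face that carries C7, α the opposite face; Cα is the side-chain carbon bonded to C2.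
Remark on the chemistry: 2,4-dienes, dienols and dienolates of the carane ring are norcaradienes and open to cycloheptatrienes with loss of chirality. No intermediate has C2=C3 together with C4=C5 or with a C5 ketone.
Assumption: the configurations at the spiro carbon and the adjacent CH(prenyl) carbon of the target are taken to be those favoured when the last ring closure is reversible.

**Step 1**
Reactants: 1 (+)-3-carene
Product: 3 car-3-ene-2,5-dione, via car-3-en-5-one 2 (not isolated)
Conditions: Rh2(cap)4 (1 mol%; cap = caprolactamate), t-BuOOH (70% in water, excess, in portions), 1,2-dichloroethane, 40 °C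
Reagents that add atoms: tert-butyl hydroperoxide CC(C)(C)OO
Why: radical allylic oxidation with tert-butylperoxyl converts the C5 methylene to the enone and then the γ-methylene C2 of that enone to the ene-dione; no base is present that could enolise the enone, and the cyclopropane stereocentres are untouched.

**Step 2**
Reactants: 3 car-3-ene-2,5-dione
Product: 5 5β-hydroxycar-2-en-2-yl triflate, via dilithium enolate alkoxide 4 (not isolated)
Conditions: LiBH(s-Bu)3 (2.2 equiv), THF, −78 °C; then PhNTf2 (1.1 equiv), −78 to 0 °C
Reagents that add atoms: N-phenylbis(trifluoromethanesulfonimide) O=S(=O)(N(c1ccccc1)S(=O)(=O)C(F)(F)F)C(F)(F)F; lithium tri-sec-butylborohydride [Li+].CCC(C)[BH-](C(C)CC)C(C)CC (lithium of intermediate 4 only)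
Why: reductive enolate trapping, in which hydride adds 1,4 to the unsubstituted carbon C4 to give the C2 enolate, a second hydride reduces the C5 ketone from the α-face (the carbinol centre is removed again in step 7), and PhNTf2 triflates the enolate oxygen in preference to the hindered secondary alkoxide.

**Step 3**
Reactants: 6 methyl propiolate
Product: 7 methyl 2-(tributylstannyl)acrylate
Conditions: Bu3SnH, Pd(PPh3)4 (2 mol%), THF, 0 °C to rt
Reagents that add atoms: tributyltin hydride CCCC[SnH](CCCC)CCCC
Why: palladium-catalysed hydrostannation of a propiolate is a syn addition that places tin on the ester-bearing carbon.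

**Step 4**
Reactants: 5 5β-hydroxycar-2-en-2-yl triflate; 7 methyl 2-(tributylstannyl)acrylate
Product: 8 methyl 2-(5β-hydroxycar-2-en-2-yl)acrylate
Conditions: Pd(PPh3)4 (5 mol%), CuI (20 mol%), LiCl, DMF, 50 °C
Reagents that add atoms: none
Why: Stille coupling of an enol triflate with an alkenylstannane, with LiCl and CuI to speed transmetalation of the hindered partners, forms the C2–Cα bond on sp2 carbon without a new stereocentre.

**Step 5**
Reactants: 8 methyl 2-(5β-hydroxycar-2-en-2-yl)acrylate
Product: 9 methyl 2-(2α,3α-epoxy-5β-hydroxycaran-2-yl)acrylate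
Conditions: mCPBA, CH2Cl2, 0 °C
Reagents that add atoms: 3-chloroperbenzoic acid OOC(=O)c1cccc(Cl)c1
Why: the tetrasubstituted ring alkene is epoxidised in preference to the electron-poor acrylate alkene, and the peracid comes from the α-face because the endo methyl of C7 shields the β-face (as in 2-carene), which sets C2 with oxygen α and the carbon chain β.

**Step 6**
Reactants: 9 methyl 2-(2α,3α-epoxy-5β-hydroxycaran-2-yl)acrylate
Product: 10 methyl (2α,3α-epoxy-5β-hydroxycaran-2-yl)oxoacetate
Conditions: O3, CH2Cl2/MeOH, −78 °C; then Me2S
Reagents that add atoms: ozone [O-][O+]=O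
Why: ozonolysis of the only alkene, a 2-substituted acrylate, gives the α-keto ester.

**Step 7**
Reactants: 10 methyl (2α,3α-epoxy-5β-hydroxycaran-2-yl)oxoacetate
Product: 12 methyl (2α-hydroxy-5-oxocar-3-en-2β-yl)oxoacetate, via epoxy diketo ester 11 (not isolated)
Conditions: Dess–Martin periodinane, CH2Cl2, 0 °C to rt; then Et3N, 0 °C
Reagents that add atoms: none
Why: Dess–Martin oxidation gives a β,γ-epoxy ketone that undergoes E1cB opening (enolisation at C4, cleavage of the C3–O bond) to the γ-hydroxy enone, with the alkene placed at C3=C4 and the C2–O bond and configuration retained.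

**Step 8**
Reactants: 12 methyl (2α-hydroxy-5-oxocar-3-en-2β-yl)oxoacetate; 13 allyl bromide
Product: 14 methyl 2-hydroxy-2-(2α-hydroxy-5-oxocar-3-en-2β-yl)pent-4-enoate (allyl analogue of the diol ester precursor)
Conditions: In powder, THF/H2O (1:1), rt
Reagents that add atoms: none
Why: Barbier allylation with allylindium is selective for the α-keto ester ketone over the hindered enone, and chelation of the metal between the C2 hydroxyl and the ketone oxygen lets allyl add from the C3 side, away from C7 on C1, which sets Cα; allyl stands in for prenyl because prenyl-metal reagents add through their tertiary carbon and a prenyl alkene would cyclise in the acid of step 9.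

**Step 9**
Reactants: 14 methyl 2-hydroxy-2-(2α-hydroxy-5-oxocar-3-en-2β-yl)pent-4-enoate
Product: 15 methyl 1-allyl-7a-hydroxy-3,3,7-trimethyl-5-oxo-1,3,3a,4,5,7a-hexahydroisobenzofuran-1-carboxylate (cis-fused)
Conditions: BF3·OEt2 (20 mol%), CH2Cl2, −40 to 0 °C
Reagents that add atoms: none
Why: BF3 activates the C5 carbonyl; the external cyclopropane bond C6–C7, which overlaps with the carbonyl π system, polarises towards the tertiary carbon C7, the Cα hydroxyl captures C7, and C6 becomes the α-carbon of an enol that tautomerises to the enone. The reaction type is the acid-promoted homo-conjugate opening of a cyclopropyl ketone by an oxygen nucleophile, known for caren-5-ones in protic media, here run intramolecularly. The tetrahydrofuran closes in a 5-exo-tet mode and is cis-fused because the C1–C7 and C2–Cα bonds are both on the β-face. No stereocentre is formed (C7 carries two methyls, C6 becomes CH2) and C1 keeps the carene configuration. The step needs cleavage of C6–C7 and not of the ring-fusion bond C1–C6, which better overlap and the tertiary cation character secure, and attack by the Cα hydroxyl and not the C2 hydroxyl, which could only give an oxetane. The allyl group is not protonated under these conditions, and catalytic acid at low temperature limits dehydration of the 4-hydroxycyclohexenone to a phenol.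

**Step 10**
Reactants: 15 tetrahydrofuran–cyclohexenone ester
Product: 16 1-allyl-1-(hydroxymethyl)-3,3,7-trimethyl-1,3,3a,4,5,7a-hexahydroisobenzofuran-5,7a-diol (C5 epimers)
Conditions: i-Bu2AlH (excess), CH2Cl2, −78 to 0 °C; aq. potassium sodium tartrate
Reagents that add atoms: none
Why: i-Bu2AlH reduces the ester to the primary alcohol and the enone carbonyl 1,2 to the allylic alcohol, whose new centre at C5 is of no consequence because step 11 removes it.

**Step 11**
Reactants: 16 triol
Product: 17 1-allyl-7a-hydroxy-3,3,7-trimethyl-5-oxo-1,3,3a,4,5,7a-hexahydroisobenzofuran-1-carbaldehyde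
Conditions: Dess–Martin periodinane, CH2Cl2, 0 °C to rt
Reagents that add atoms: none
Why: Dess–Martin oxidation converts the primary alcohol to the aldehyde and the allylic alcohol to the enone, leaves the tertiary alcohol alone, and the aldehyde has no α-hydrogen to epimerise.

**Step 12**
Reactants: 17 keto aldehyde
Product: 18 cage α-ketol (bicyclo[2.2.2]octenone with bridgeheads C2 and C5; allyl on Cα, methyl on C3, hydroxyl on C2 and C5)
Conditions: 2-mesityl-6,7-dihydro-5H-pyrrolo[2,1-c][1,2,4]triazol-2-ium chloride (20 mol%), DBU (20 mol%), THF, rt to 40 °C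
Reagents that add atoms: none
Why: carbene-catalysed intramolecular crossed aldehyde–ketone benzoin reaction, in which the Breslow intermediate adds 1,2 to the C5 carbonyl in a six-membered closure (Stetter addition to C3 would need a four-membered ring), and the tether reaches C5 only from the β-face, so the ring fixes the new bridgehead carbinol centre.

**Step 13**
Reactants: 18 cage α-ketol
Product: 19 cage enal (C10 as CHO)
Conditions: SeO2, 1,4-dioxane, 80 °C
Reagents that add atoms: selenium dioxide O=[Se]=O
Why: Riley allylic oxidation (ene reaction, then [2,3] shift) at C10, the only allylic C–H position of the trisubstituted alkene since C2 and C5 are quaternary, continues to the enal, while the monosubstituted allyl alkene reacts far more slowly and the ketone has no α-hydrogen.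

**Step 14**
Reactants: 19 cage enal; 20 2-methyl-2-butene
Product: 21 cage enal with prenyl on Cα
Conditions: second-generation Grubbs catalyst (10 mol%), 20 in excess, CH2Cl2, 40 °C
Reagents that add atoms: none
Why: cross-metathesis of the terminal allyl alkene with 2-methyl-2-butene gives the prenyl group, and the trisubstituted conjugated alkene of the enal does not take part.

**Step 15**
Reactants: 21 cage enal with prenyl
Product: 22 cage β-hydroxy acid
Conditions: NaClO2, NaH2PO4, 2-methyl-2-butene, t-BuOH/H2O, rt
Reagents that add atoms: sodium chlorite [Na+].[O-]Cl=O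
Why: Pinnick oxidation of the enal to the acid, with the alkene scavenger removing hypochlorous acid so that the prenyl group is not attacked.

**Step 16**
Reactants: 23 1,2,3,5-tetramethoxybenzene; 24 prenyl bromide
Product: 26 1,2,3,5-tetramethoxy-4-prenylbenzene, via aryllithium 25 (not isolated)
Conditions: n-BuLi, TMEDA, THF, 0 °C; CuBr·SMe2 (10 mol%), then 24, −78 °C to rt
Reagents that add atoms: n-butyllithium [Li]CCCC (lithium of intermediate 25 only)
Why: directed ortho-lithiation between two methoxy groups followed by copper-catalysed SN2 allylation gives the linear prenyl arene.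

**Step 17**
Reactants: 26 1,2,3,5-tetramethoxy-4-prenylbenzene
Product: 27 2,6-dimethoxy-3-prenyl-1,4-benzoquinone
Conditions: (NH4)2Ce(NO3)6, MeCN/H2O, 0 °C
Reagents that add atoms: water O
Why: oxidative demethylation of the para-dimethoxy pair by the cerium oxidant gives the p-quinone and leaves the two flanking methoxy groups and the prenyl group in place.

**Step 18**
Reactants: 27 2,6-dimethoxy-3-prenyl-1,4-benzoquinone
Product: 28 2,6-dihydroxy-3-prenyl-1,4-benzoquinone
Conditions: 2 M NaOH, MeOH, 50 °C; then 1 M HCl
Reagents that add atoms: sodium hydroxide [Na+].[OH-]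
Why: the methoxyquinone carbons are vinylogous esters and are hydrolysed by addition–elimination of hydroxide.

**Step 19**
Reactants: 28 2,6-dihydroxy-3-prenyl-1,4-benzoquinone; 29 3-methylbut-2-enal
Product: 30 7-hydroxy-2,2-dimethyl-6-prenyl-2H-chromene-5,8-dione
Conditions: pyridine, 100 °C
Reagents that add atoms: none
Why: Knoevenagel condensation at the only free nucleophilic ring carbon, then oxa-6π electrocyclisation through the neighbouring hydroxyl, fuses the 2,2-dimethylpyran as it does for 2-hydroxynaphthoquinone with enals, and the hydroxyl next to the prenyl group stays free.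

**Step 20**
Reactants: 22 cage β-hydroxy acid; 30 7-hydroxy-2,2-dimethyl-6-prenyl-2H-chromene-5,8-dione
Product: 32 target CNP0222516.1, via quinonyl ester 31 (not isolated)
Conditions: EDC·HCl, DMAP (20 mol%), CH2Cl2, 0 °C to rt; then Et3N (20 mol%), rt
Reagents that add atoms: none
Why: Proposed new method: Steglich acylation puts the cage acyl group on the quinone hydroxyl; in ester 31 the C2 tertiary hydroxyl then adds in a 6-exo-trig oxa-Michael reaction to the acyloxy-bearing quinone carbon (β-carbon of the enone next to the prenyl carbon), and the enolate is protonated at the prenyl-bearing carbon to give the acyloxy/alkoxy ketal; the closest known reaction types are intramolecular oxa-Michael addition of alcohols to quinones and enones and ketalisation of enolised 1,2-diketones; the spiro centre and the CH(prenyl) centre should settle under thermodynamic control because the addition is reversible and the CH is enolisable.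

**Compound list**
1 | (+)-3-carene, (1S,6R)-3,7,7-trimethylbicyclo[4.1.0]hept-3-ene | CC1=CC[C@@H]2[C@H](C1)C2(C)C | starting material
2 | car-3-en-5-one | CC1=CC(=O)[C@@H]2[C@@H](C2(C)C)C1 | intermediate
3 | car-3-ene-2,5-dione | CC1=CC(=O)[C@@H]2[C@@H](C2(C)C)C1=O | intermediate
4 | dilithium 5β-oxidocar-2-en-2-olate | CC1=C([O-])[C@H]2[C@H](C2(C)C)[C@H]([O-])C1.[Li+].[Li+] | intermediate
5 | 5β-hydroxycar-2-en-2-yl trifluoromethanesulfonate | CC1=C(OS(=O)(=O)C(F)(F)F)[C@H]2[C@H](C2(C)C)[C@H](O)C1 | intermediate
6 | methyl propiolate | C#CC(=O)OC | starting material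
7 | methyl 2-(tributylstannyl)acrylate | C=C(C(=O)OC)[Sn](CCCC)(CCCC)CCCC | intermediate
8 | methyl 2-(5β-hydroxycar-2-en-2-yl)acrylate | CC1=C(C(=C)C(=O)OC)[C@H]2[C@H](C2(C)C)[C@H](O)C1 | intermediate
9 | methyl 2-(2α,3α-epoxy-5β-hydroxycaran-2-yl)acrylate | C[C@]12O[C@@]1(C(=C)C(=O)OC)[C@H]3[C@H](C3(C)C)[C@H](O)C2 | intermediate
10 | methyl (2α,3α-epoxy-5β-hydroxycaran-2-yl)oxoacetate | C[C@]12O[C@@]1(C(=O)C(=O)OC)[C@H]3[C@H](C3(C)C)[C@H](O)C2 | intermediate
11 | methyl (2α,3α-epoxy-5-oxocaran-2-yl)oxoacetate | C[C@]12O[C@@]1(C(=O)C(=O)OC)[C@H]3[C@H](C3(C)C)C(=O)C2 | intermediate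
12 | methyl (2α-hydroxy-5-oxocar-3-en-2β-yl)oxoacetate | CC1=CC(=O)[C@@H]2[C@@H](C2(C)C)[C@@]1(O)C(=O)C(=O)OC | intermediate
13 | allyl bromide | C=CCBr | starting material
14 | methyl 2-hydroxy-2-(2α-hydroxy-5-oxocar-3-en-2β-yl)pent-4-enoate (key-step precursor, allyl in place of prenyl) | CC1=CC(=O)[C@@H]2[C@@H](C2(C)C)[C@@]1(O)[C@](O)(CC=C)C(=O)OC | intermediate
15 | methyl 1-allyl-7a-hydroxy-3,3,7-trimethyl-5-oxo-1,3,3a,4,5,7a-hexahydroisobenzofuran-1-carboxylate (key-step product, cis-fused) | CC1=CC(=O)C[C@H]2C(C)(C)O[C@@](CC=C)(C(=O)OC)[C@@]12O | intermediate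
16 | 1-allyl-1-(hydroxymethyl)-3,3,7-trimethyl-1,3,3a,4,5,7a-hexahydroisobenzofuran-5,7a-diol (C5 epimers) | CC1=CC(O)C[C@H]2C(C)(C)O[C@@](CC=C)(CO)[C@@]12O | intermediate
17 | 1-allyl-7a-hydroxy-3,3,7-trimethyl-5-oxo-1,3,3a,4,5,7a-hexahydroisobenzofuran-1-carbaldehyde | CC1=CC(=O)C[C@H]2C(C)(C)O[C@@](CC=C)(C=O)[C@@]12O | intermediate
18 | cage α-ketol (allyl on Cα, methyl on C3) | CC1=C[C@]3(O)C[C@H]4C(C)(C)O[C@@](CC=C)(C3=O)[C@@]14O | intermediate
19 | cage enal (allyl on Cα) | O=CC1=C[C@]3(O)C[C@H]4C(C)(C)O[C@@](CC=C)(C3=O)[C@@]14O | intermediate
20 | 2-methyl-2-butene | CC=C(C)C | starting material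
21 | cage enal (prenyl on Cα) | O=CC1=C[C@]3(O)C[C@H]4C(C)(C)O[C@@](CC=C(C)C)(C3=O)[C@@]14O | intermediate
22 | cage β-hydroxy acid | OC(=O)C1=C[C@]3(O)C[C@H]4C(C)(C)O[C@@](CC=C(C)C)(C3=O)[C@@]14O | intermediate
23 | 1,2,3,5-tetramethoxybenzene | COc1cc(OC)c(OC)c(OC)c1 | starting material
24 | prenyl bromide | CC(C)=CCBr | starting material
25 | 2,3,4,6-tetramethoxyphenyllithium | [Li]c1c(OC)cc(OC)c(OC)c1OC | intermediate
26 | 1,2,3,5-tetramethoxy-4-prenylbenzene | COc1cc(OC)c(OC)c(OC)c1CC=C(C)C | intermediate
27 | 2,6-dimethoxy-3-prenyl-1,4-benzoquinone | COC1=CC(=O)C(CC=C(C)C)=C(OC)C1=O | intermediate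
28 | 2,6-dihydroxy-3-prenyl-1,4-benzoquinone | OC1=CC(=O)C(CC=C(C)C)=C(O)C1=O | intermediate
29 | 3-methylbut-2-enal | CC(C)=CC=O | starting material
30 | 7-hydroxy-2,2-dimethyl-6-prenyl-2H-chromene-5,8-dione | CC(C)=CCC1=C(O)C(=O)C2=C(C=CC(C)(C)O2)C1=O | intermediate
31 | quinonyl ester of 22 with 30 (acyl on the C7 oxygen of the chromenedione) | CC(C)=CCC1=C(OC(=O)C3=C[C@]4(O)C[C@H]5C(C)(C)O[C@@](CC=C(C)C)(C4=O)[C@@]35O)C(=O)C2=C(C=CC(C)(C)O2)C1=O | intermediate
32 | CNP0222516.1 | CC(C)=CC[C@H]1C(=O)C2=C(OC(C)(C)C=C2)C(=O)[C@@]12OC(=O)C1=C[C@]3(O)C[C@H]4C(C)(C)O[C@@](CC=C(C)C)(C3=O)[C@@]14O2 | target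

**Step count**
Total: 20 steps. Longest linear sequence: 15 steps (steps 1, 2, 4 to 15 and 20).

**Steps most likely to fail**

Step 20. The ester may form but the ring closure may not follow: the oxa-Michael addition can stay on the side of the quinone, the acyl group can be lost again from the vinylogous anhydride, or the closure can settle on the other spiro configuration. The fallback sets out from 30 and 22 and comes back at 32. Compound 30 is O-methylated (Me3SiCHN2, MeOH/toluene) to 7-methoxy-2,2-dimethyl-6-prenyl-2H-chromene-5,8-dione F1. F1 and 22 are then heated with camphorsulfonic acid in benzene over 4 Å molecular sieves. This is an acid-catalysed ketal exchange on a vinylogous ester, known for β-alkoxy enones with diols and for β-hydroxy acids with enol ethers (1,3-dioxan-4-one formation). The C2 hydroxyl and the carboxyl group replace methanol at the methoxy-bearing carbon, and the resulting enol ketonises at the prenyl-bearing carbon.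

Step 12. The benzoin equilibrium may not favour the strained cage (enone conjugation is lost), the hindered aldehyde may form the Breslow intermediate slowly, and base may cleave the β-hydroxy aldehyde by retro-aldol reaction. The fallback sets out from 17 and comes back at 18. Reductive ketyl coupling (SmI2, t-BuOH, THF, −78 °C) joins the aldehyde carbon to C5 and gives the cage cis-diol F2. Oxidation of its secondary alcohol (SO3·pyridine, DMSO, Et3N) then gives 18.

Step 9. Acid may dehydrate the 4-hydroxycyclohexenone to a phenol, cleave the ring-fusion bond, or leave the tertiary cation to eliminate before the hydroxyl closes. The fallback sets out from 14 and comes back at 15, and it separates bond cleavage from ring closure. Me3SiI (CH2Cl2, −40 °C, aqueous work-up) opens the cyclopropyl ketone by iodide attack at C7 to the tertiary iodide F3. AgOTf with 2,6-di-tert-butyl-4-methylpyridine (CH2Cl2, −20 °C) then closes the tetrahydrofuran by silver-assisted substitution with the Cα hydroxyl.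

**Further compounds**
F1 | step 20 | 7-methoxy-2,2-dimethyl-6-prenyl-2H-chromene-5,8-dione | COC1=C(CC=C(C)C)C(=O)C2=C(OC(C)(C)C=C2)C1=O
F2 | step 12 | cage cis-diol (secondary carbinol in place of the bridge ketone of 18; carbinol CH configuration not defined) | CC1=C[C@]3(O)C[C@H]4C(C)(C)O[C@@](CC=C)(C3O)[C@@]14O
F3 | step 9 | methyl 2-hydroxy-2-[(1-hydroxy-6-(2-iodopropan-2-yl)-2-methyl-4-oxocyclohex-2-en-1-yl)]pent-4-enoate (tertiary iodide from 14) | CC1=CC(=O)C[C@@H](C(C)(C)I)[C@@]1(O)[C@](O)(CC=C)C(=O)OC
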